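The product of the amber run stops growing: from 1.25 d to 3.00 d the two products together read 63.2 % of the substrate charged. That is 0.126 M of product from 0.44 M of partner. If that charge was spent, as we assume, 0.314 M of partner went another way, more than into product.

| flask | left-handed substrate | right-handed substrate | partner | racemization catalyst | remark | time |
|---|---|---|---|---|---|---|
| amber | 0.10 M | 0.10 M | 0.44 M | 0.54 mM | run made earlier |  |
| flask | 0.20 M | 0.20 M | 0.440 M | 0.54 mM |  | 10 d |

amber run (percent of the left-handed substrate and right-handed substrate together charged)

| time / d | left-handed product / % | right-handed product / % | left-handed substrate / % |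
|---|---|---|---|
| 0.167 | 25.3 | 15.6 | 26.1 |
| 0.500 | 35.8 | 23.6 | 14.6 |
| 0.833 | 35.4 | 25.9 | 14.5 |
| 1.25 | 36.5 | 25.5 | 13.2 |
| 1.67 | 37.9 | 25.9 | 15.1 |
| 2.50 | 38.6 | 25.8 | 12.9 |
| 3.00 | 37.1 | 25.4 | 14.3 |

(scatter of a reading: 1 percentage point)

- partner is single-handed; left-handed substrate and right-handed substrate are mirror images of each other, charged as a racemate, each of them at the stated concentration
- an excess is below zero if the other one leads
- the handed part of partner does not stay in what it makes, so the products of the two hands are mirror images too

1. left-handed product and right-handed product together, in percent of the left-handed substrate and right-handed substrate charged together, at 10 d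
2. excess of left-handed product over right-handed product in the product at 10 d
3. whether the exchange between left-handed substrate and right-handed substrate keeps pace with the reaction: how far the product's excess at 10 d gets from its value without exchange to its value with instant exchange (above 80 % keeps pace, below 20 % hardly takes part, else lags behind)

We suppose that partner meets free substrate S, both hands at one mean rate constant, and also suffers a first-order loss. Then partner spent = product + D·ln(S0/S), where S0 is the substrate charged. The amber figures give 0.314 M for D, the break-even concentration, the free substrate at which partner goes equally to product and to loss.

Now the settings. Substrate changes: the flask holds 0.400 M of both hands, twice the amber charge. With S at 0.5 of S0, our balance needs 0.418 M of partner, less than the 0.440 M charged. One step along the slope gives 52.2 % of the flask's substrate as product, a lower percentage than in amber, though more product, 0.209 M. Partner stands at the amber value. Time grows to 10 d, but the amber readings are flat, so we credit the added days with nothing. Catalyst stays at 0.54 mM, and in amber the left-handed substrate and left-handed product together read 51.4 % against 50.0 % charged, so we expect little exchange.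

The forecast gives 50 %, slightly below our figure, an excess of 21 %, and exchange that hardly takes part: “The extra days do nothing once the reaction has stalled.”

The flask gives 52.5 %, an excess of 19.1 %, and exchange that hardly takes part, at 3.9 % of the way.

    racemization catalyst → spent catalyst (k = 7.45 × 10⁻⁴ min⁻¹)
    partner + right-handed substrate → right-handed product (k = 0.00561 L mol⁻¹ min⁻¹)
    partner + left-handed substrate → left-handed product (k = 0.00986 L mol⁻¹ min⁻¹)
    left-handed substrate + racemization catalyst ⇌ right-handed substrate + racemization catalyst, rate k4*[racemization catalyst]*[left-handed substrate] forward; the back reaction follows from the equilibrium constant (k = 0.229 L mol⁻¹ min⁻¹)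
    partner → decomposed reagent (k = 0.00232 min⁻¹)
    racemization catalyst ⇌ dormant form (K = 1.00, k = 3.98 × 10⁻⁴ min⁻¹)

Partner, the limiting reagent, reads 0.342 % of its charge at 1.00 d and 0 % at 10.0 d. With D, the flask's conversion implies 0.234 M of partner lost, and decomposed reagent stands at 0.230 M.

In the same flask charged with 1.1 M of partner, S falling by one power of ten, to 10.0 % of S0, costs 1.08 M, close to that charge, so D gives about 90.0 % product. That neighbour gives 89.6 %.

(The numbers in the tables were generated by integration on assumed constants; the scatter is artificial.)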